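**Assumption:** 2,4,6-trihydroxybenzaldehyde, tert-butyl 3-oxo-3,6-dihydropyridine-1(2H)-carboxylate and 3,4-dimethoxybenzoyl chloride are bought. The target is the cis-(3'S,4'R) compound (rohitukine 3'-O-veratrate). The route is a design and has not been run experimentally.

## Retrosynthetic overview

1. Final operations: MOM removal, and cis-selective hydrogenation of a C4'=C5' alkene (sets C4').
2. C8–C4' bond: Suzuki coupling of an 8-iodochromone (east) with an enantioenriched alkenyl boronate that already carries the C3' veratrate (west).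
3. East: the pyran-4-one ring is the only ring built, by a 6-endo oxa-Michael closure of an o-hydroxyaryl ynone derived from 2,4,6-trihydroxybenzaldehyde.
4. West: the piperidine ring is bought as an N-Boc dihydropyridinone; α-iodination, CBS reduction (sets C3'), borylation, N-Boc to N-Me, then esterification.

## East fragment

**Step 1**
Reactants: 1 2,4,6-trihydroxybenzaldehyde; 2 chloromethyl methyl ether
Product: 3 2-hydroxy-4,6-bis(methoxymethoxy)benzaldehyde
Conditions: MOMCl (2.2 equiv), i-Pr2NEt, CH2Cl2, 0 °C → rt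
Reagents that add atoms: MOMCl, COCCl
Why: O-alkylation (Williamson type) of the 4-OH and one ortho OH; the remaining ortho OH is hydrogen-bonded to the aldehyde and stays free.

**Step 2**
Reactants: 3; 4 benzyltrimethylammonium dichloroiodate
Product: 5 2-hydroxy-3-iodo-4,6-bis(methoxymethoxy)benzaldehyde
Conditions: BnMe3N·ICl2 (1.05 equiv), NaHCO3, CH2Cl2–MeOH, rt
Reagents that add atoms: BnMe3N·ICl2, C[N+](C)(C)Cc1ccccc1.Cl[I-]Cl
Why: Electrophilic aromatic iodination directed ortho to the free chelated phenol (as in C6 iodination of 5-hydroxy-7-alkoxyflavones), so the iodine sits next to the future ring oxygen, which fixes the C8 regiochemistry.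

**Step 3**
Reactants: 5; 6 1-propynylmagnesium bromide
Product: 7 1-[2-hydroxy-3-iodo-4,6-bis(methoxymethoxy)phenyl]but-2-yn-1-ol (racemic)
Conditions: 1-propynylMgBr (2.5 equiv), THF, −20 → 0 °C; aq NH4Cl
Reagents that add atoms: 1-propynylmagnesium bromide, CC#C[Mg]Br
Why: Grignard 1,2-addition to the aldehyde (first equivalent deprotonates the phenol; alkynyl Grignards do not exchange with ArI); the carbinol centre is removed in step 4.

**Step 4**
Reactants: 7
Product: 8 1-[2-hydroxy-3-iodo-4,6-bis(methoxymethoxy)phenyl]but-2-yn-1-one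
Conditions: activated MnO2, CH2Cl2, rt
Reagents that add atoms: none
Why: MnO2 selectively oxidises the benzylic/propargylic alcohol to the ynone without touching MOM ethers or the aryl iodide.

**Step 5 (key ring closure)**
Reactants: 8
Product: 9 8-iodo-5,7-bis(methoxymethoxy)-2-methyl-4H-chromen-4-one
Conditions: Et2NH (1.5 equiv), EtOH, rt → 40 °C
Reagents that add atoms: none
Why: Intramolecular oxa-Michael addition of the only free phenol to the ynone (amine-mediated, via the β-aminoenone) closes the pyranone 6-endo and avoids the 5-exo aurone mode.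

## West fragment

**Step 6**
Reactants: 10 tert-butyl 3-oxo-3,6-dihydropyridine-1(2H)-carboxylate; 11 iodine
Product: 12 tert-butyl 4-iodo-3-oxo-3,6-dihydropyridine-1(2H)-carboxylate
Conditions: I2 (1.5 equiv), pyridine–CH2Cl2, 0 °C → rt
Reagents that add atoms: iodine, II
Why: Johnson α-iodination of a cyclic enone (pyridine conjugate addition, enolate iodination, elimination) puts iodine on the α-vinyl carbon only.

**Step 7**
Reactants: 12
Product: 13 tert-butyl (3R)-3-hydroxy-4-iodo-3,6-dihydropyridine-1(2H)-carboxylate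
Conditions: (S)-Me-CBS (15 mol%), BH3·SMe2, THF, −20 °C
Reagents that add atoms: none
Why: Corey–Bakshi–Shibata reduction with the iodovinyl side as the large group sets the carbinol centre; the (3R) label here is the same spatial arrangement as 3'S in the target (CIP priorities change when I is replaced).

**Step 8**
Reactants: 13; 14 bis(pinacolato)diboron
Product: 15 tert-butyl (3S)-3-hydroxy-4-(4,4,5,5-tetramethyl-1,3,2-dioxaborolan-2-yl)-3,6-dihydropyridine-1(2H)-carboxylate
Conditions: B2pin2, PdCl2(dppf), KOAc, dioxane, 80 °C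
Reagents that add atoms: B2pin2, CC1(C)OB(OC1(C)C)B1OC(C)(C)C(C)(C)O1
Why: Miyaura borylation of the alkenyl iodide; the free allylic OH cannot ionise to a π-allyl and the stereocentre is untouched.

**Step 9**
Reactants: 15; 16 formaldehyde
Product: 17 (3S)-1-methyl-4-(4,4,5,5-tetramethyl-1,3,2-dioxaborolan-2-yl)-1,2,3,6-tetrahydropyridin-3-ol
Conditions: 4 M HCl/dioxane, 0 °C → rt; then 37% aq HCHO, NaBH(OAc)3, Et3N, CH2Cl2, rt
Reagents that add atoms: formaldehyde, C=O
Why: Acidolysis of Boc then reductive amination installs N-methyl (alkenyl-Bpin tolerates both); done before esterification to avoid O→N acyl shift in a free amino ester.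

**Step 10**
Reactants: 17; 18 3,4-dimethoxybenzoyl chloride
Product: 19 (3S)-1-methyl-4-(4,4,5,5-tetramethyl-1,3,2-dioxaborolan-2-yl)-1,2,3,6-tetrahydropyridin-3-yl 3,4-dimethoxybenzoate
Conditions: 18 (1.2 equiv), Et3N, DMAP (cat.), CH2Cl2, 0 °C → rt
Reagents that add atoms: 3,4-dimethoxybenzoyl chloride, COc1ccc(C(=O)Cl)cc1OC
Why: DMAP-catalysed acylation of the only OH; the C–O bond is not broken, so configuration is retained.

## Union and endgame

**Step 11**
Reactants: 9; 19
Product: 20 (3S)-4-[5,7-bis(methoxymethoxy)-2-methyl-4-oxo-4H-chromen-8-yl]-1-methyl-1,2,3,6-tetrahydropyridin-3-yl 3,4-dimethoxybenzoate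
Conditions: Pd(OAc)2/SPhos (5/10 mol%), K3PO4, dioxane–H2O, 60 °C
Reagents that add atoms: none (both partners are reactants)
Why: Suzuki–Miyaura sp2–sp2 coupling with a ligand suited to di-ortho-substituted aryl halides; oxidative addition to ArI outpaces ionisation of the allylic ester, and mild phosphate base spares chromone, ester and MOM groups.

**Step 12**
Reactants: 20
Product: 21 (3S,4R)-4-[5,7-bis(methoxymethoxy)-2-methyl-4-oxo-4H-chromen-8-yl]-1-methylpiperidin-3-yl 3,4-dimethoxybenzoate
Conditions: H2 (1–3 atm), PtO2, EtOAc, AcOH (1 equiv), rt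
Reagents that add atoms: none
Why: Heterogeneous syn-hydrogenation; A(1,2) strain with the bulky aryl holds the C3' acyloxy group pseudo-axial, so H2 adds to the opposite face and gives the cis-(3S,4R) product. Pt is chosen over Pd to limit allylic C–O hydrogenolysis and double-bond migration.

**Step 13**
Reactants: 21
Product: 22 chrotacumine D, (3S,4R)-4-(5,7-dihydroxy-2-methyl-4-oxo-4H-chromen-8-yl)-1-methylpiperidin-3-yl 3,4-dimethoxybenzoate
Conditions: 3 M aq HCl, i-PrOH–THF, 45 °C; then NaHCO3
Reagents that add atoms: none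
Why: Acid-catalysed acetal hydrolysis removes both phenolic MOM ethers; the hindered secondary benzoate, the aryl methyl ethers and both stereocentres are stable under these conditions.

## Compound list

1 | 2,4,6-trihydroxybenzaldehyde | O=Cc1c(O)cc(O)cc1O | starting material
2 | chloromethyl methyl ether | COCCl | starting material (reagent)
3 | 2-hydroxy-4,6-bis(methoxymethoxy)benzaldehyde | COCOc1cc(O)c(C=O)c(OCOC)c1 | intermediate
4 | benzyltrimethylammonium dichloroiodate | C[N+](C)(C)Cc1ccccc1.Cl[I-]Cl | starting material (reagent)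
5 | 2-hydroxy-3-iodo-4,6-bis(methoxymethoxy)benzaldehyde | COCOc1cc(OCOC)c(C=O)c(O)c1I | intermediate
6 | 1-propynylmagnesium bromide | CC#C[Mg]Br | starting material (reagent)
7 | 1-[2-hydroxy-3-iodo-4,6-bis(methoxymethoxy)phenyl]but-2-yn-1-ol (racemic) | CC#CC(O)c1c(O)c(I)c(OCOC)cc1OCOC | intermediate
8 | 1-[2-hydroxy-3-iodo-4,6-bis(methoxymethoxy)phenyl]but-2-yn-1-one | CC#CC(=O)c1c(O)c(I)c(OCOC)cc1OCOC | intermediate
9 | 8-iodo-5,7-bis(methoxymethoxy)-2-methyl-4H-chromen-4-one | Cc1cc(=O)c2c(OCOC)cc(OCOC)c(I)c2o1 | intermediate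
10 | tert-butyl 3-oxo-3,6-dihydropyridine-1(2H)-carboxylate | CC(C)(C)OC(=O)N1CC=CC(=O)C1 | starting material
11 | iodine | II | starting material (reagent)
12 | tert-butyl 4-iodo-3-oxo-3,6-dihydropyridine-1(2H)-carboxylate | CC(C)(C)OC(=O)N1CC=C(I)C(=O)C1 | intermediate
13 | tert-butyl (3R)-3-hydroxy-4-iodo-3,6-dihydropyridine-1(2H)-carboxylate | O[C@@H]1CN(C(=O)OC(C)(C)C)CC=C1I | intermediate
14 | bis(pinacolato)diboron | CC1(C)OB(OC1(C)C)B1OC(C)(C)C(C)(C)O1 | starting material (reagent)
15 | tert-butyl (3S)-3-hydroxy-4-(pinacolboryl)-3,6-dihydropyridine-1(2H)-carboxylate | O[C@@H]1CN(C(=O)OC(C)(C)C)CC=C1B2OC(C)(C)C(C)(C)O2 | intermediate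
16 | formaldehyde | C=O | starting material (reagent)
17 | (3S)-1-methyl-4-(pinacolboryl)-1,2,3,6-tetrahydropyridin-3-ol | O[C@@H]1CN(C)CC=C1B2OC(C)(C)C(C)(C)O2 | intermediate
18 | 3,4-dimethoxybenzoyl chloride | COc1ccc(C(=O)Cl)cc1OC | starting material
19 | (3S)-1-methyl-4-(pinacolboryl)-1,2,3,6-tetrahydropyridin-3-yl 3,4-dimethoxybenzoate | COc1ccc(C(=O)O[C@@H]2CN(C)CC=C2B3OC(C)(C)C(C)(C)O3)cc1OC | intermediate
20 | (3S)-4-[5,7-bis(methoxymethoxy)-2-methyl-4-oxo-4H-chromen-8-yl]-1-methyl-1,2,3,6-tetrahydropyridin-3-yl 3,4-dimethoxybenzoate | COc1ccc(C(=O)O[C@@H]2CN(C)CC=C2c2c(OCOC)cc(OCOC)c3c(=O)cc(C)oc23)cc1OC | intermediate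
21 | (3S,4R)-4-[5,7-bis(methoxymethoxy)-2-methyl-4-oxo-4H-chromen-8-yl]-1-methylpiperidin-3-yl 3,4-dimethoxybenzoate | COc1ccc(C(=O)O[C@@H]2CN(C)CC[C@@H]2c2c(OCOC)cc(OCOC)c3c(=O)cc(C)oc23)cc1OC | intermediate
22 | chrotacumine D | COc1ccc(C(=O)O[C@@H]2CN(C)CC[C@@H]2c2c(O)cc(O)c3c(=O)cc(C)oc23)cc1OC | target

## Step count

Total steps: 13 (east 1–5, west 6–10, union and endgame 11–13).
Longest linear sequence: 8 steps (1→5, 11→13; the west branch 6→10, 11→13 is equally long), which is 8/13 ≈ 62% of the total.

## Three steps most likely to fail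

1. **Step 12 (cis-selective hydrogenation).** Risks are attack on the wrong face, allylic C–O hydrogenolysis and chromone over-reduction. Fallback: set both centres from a ketone instead. Methanolyse the ester of 20 to the allylic alcohol, isomerise it (or MnO2 oxidation then conjugate reduction) to the epimerisable 4-aryl-1-methylpiperidin-3-one, reduce with Ru–TsDPEN transfer hydrogenation under dynamic kinetic resolution to the cis-(3S,4R) alcohol, re-acylate with 18, then step 13.

2. **Step 11 (Suzuki coupling).** Both partners are hindered, and protodeboronation or Pd-allyl ionisation of the ester could compete. Fallback: drop the cross-coupling and make the aryl–C4' bond by carbonyl addition. Add the aryllithium from 1-benzyloxy-3,5-bis(methoxymethoxy)benzene (lithiated between the two MOM ethers) to 1-methylpiperidin-4-one. Then dehydrate, hydroborate–oxidise, Swern-oxidise and reduce the ketone by DKR hydrogenation to the cis alcohol. Finish by aryl acylation to the ynone, esterification, the same oxa-Michael closure and deprotection.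

3. **Step 2 (regioselective iodination, C3 versus C5).** Fallback: reverse the order. Mono-iodinate symmetrical aldehyde 1 first, where only one mono-iodo isomer is possible. Then bis-MOM protect, leaving free the most hindered, hydrogen-bonded OH flanked by CHO and I; this gives 5 without relying on directing effects.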